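Readings and results were computed for an exercise, noise included.

One day is the unit I reckon in, and the number I want is the first-order rate at which standing target decays, per day.

all flasks: initiator 32 mM

| flask | substrate | coupling partner | remark | time |
|---|---|---|---|---|
| grey | 2.1 M | 2.31 M | run made earlier |  |
| green | 1.1 M | 2.31 M | run made earlier |  |
| dusk | 2.1 M (fed, over 2.40 d) | 2.31 M | all but substrate at the start; substrate goes in evenly over 2.40 d, the run ends at 3.0 d | 3.0 d |
| summer | 2.1 M | 2.31 M (fed, over 2.40 d) | a stirred flask in which coupling partner is dosed at a steady rate over 2.40 d without added volume, worked up at 3.0 d | 3.0 d |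
| noon | 2.1 M | 2.31 M | everything together in a closed stirred flask, run for 3.0 d | 3.0 d |
| autumn | 2.1 M | 2.31 M | a single well-mixed tank run continuously and read at steady state, 3.0 d in it on average |  |

- grey (time / h: target / %, over-reaction product / %, substrate / %): 8.00: 47.0, 10.4, 40.1; 15.0: 43.7, 26.8, 28.0; 25.0: 32.3, 43.1, 22.7; 30.0: 27.1, 49.9, 21.4; 40.0: 19.1, 58.4, 18.6
- green (time / d: target / %, over-reaction product / %, substrate / %): 0.208: 76.5, 9.5, 7.5; 0.625: 54.8, 41.2, 0.8; 1.04: 34.6, 60.0, 0; 1.67: 18.3, 77.0, 0; 2.50: 7.8, 89.0, 0

(standard deviation of a reading: 1 percentage point)

* order of the set-ups by the share of target in all that became target or over-reaction product, at the outlet or at the end, highest first (dusk / summer / noon / autumn)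
* share of target in all that became target or over-reaction product, at the outlet or at the end, dusk
* share of target in all that became target or over-reaction product, at the outlet or at the end, summer
* share of target in all that became target or over-reaction product, at the outlet or at the end, noon
* share of target in all that became target or over-reaction product, at the outlet or at the end, autumn

- the stated concentrations are those of everything mixed, before any reaction; amounts are the same in each set-up
- the feed brings no volume worth counting
- the earlier runs were made in a closed, stirred flask

The two closed runs seem to disagree on that number. In the green run substrate reads 0% at 1.04 d, and target falls from 34.6% to 7.8% of the charge by 2.50 d. That reads as the target's decay constant, a first-order rate constant, of 1.02 d⁻¹. In the grey run target falls from 32.3% at 25.0 h to 19.1% at 40.0 h, which reckoned the same way gives a smaller 0.841 d⁻¹.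

But grey's substrate still drops from 22.7% to 18.6% over that span, so fresh target is arriving and the net fall understates the loss. Over-reaction product counts the loss directly: grey gains 15 percentage points on a logarithmic mean target of 25.1%. This reads 0.974 d⁻¹, close to green's constant. The loss therefore goes with the target present, at either substrate charge.

In the autumn tank at steady state, over-reaction product over target equals the constant times the mean stay, a Damköhler number of 3.06. My share for autumn is therefore 24.6%.

The forecast says autumn > summer > dusk > noon, with dusk 15%, summer 17%, noon 8% and autumn 23.6%, below my figure. Of dusk and summer it says “Both are uncertain because the tail rate is poorly known”.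

The flask gives autumn > dusk > summer > noon, with dusk 18.0%, summer 10.7%, noon 5.93% and autumn 24.0%. Forecast and flask part over the order of dusk and summer.

    substrate + initiating radical → chain carrier (k = 937 M⁻¹ s⁻¹)
    initiator → 2 initiating radical (k = 6.48 × 10⁻⁵ s⁻¹)
    coupling partner + chain carrier → target + initiating radical (k = 626 M⁻¹ s⁻¹)
    2 chain carrier → ended chains (k = 5.20 × 10⁸ M⁻¹ s⁻¹)
    target → over-reaction product (k = 1.22 × 10⁻⁵ s⁻¹)

The target's half-life by its own step to over-reaction product is 0.66 d, short against the 3.0 d of a run, and the constant read from the green run put the autumn tank at 24.6% where the flask gives 24.0%. Carried on the green flask from its share of 7.96% at 2.50 d to 3.0 d, the same constant gives 4.78%, and the green flask's share at that time is 4.70%.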